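**Retrosynthetic overview**
- The target comes from the triol andalusol by 6-selective acetylation. The 6,8-diol comes from a labd-7-en-6-one by nucleophilic epoxidation, then SmI2 reduction.
- The side chain is made at C11–C12 by allyl–alkyl coupling of a borane (from a C9 methylene) with 2-(bromomethyl)butadiene, itself made from isoprene. During this stage the C6 carbonyl and 18-OH are masked together as a dihydrofuran.
- The key disconnection is C3–C4. Cp2TiCl converts the epoxide carbon C4 into a nucleophilic β-titanoxy radical, which attacks a nitrile carbon. Both carbons are normally electrophilic. This closes ring A, sets quaternary C4 and frees 18-OH.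
- Quaternary C10 comes from (S)-carvone by α′-methylation and then cyanoethylation.
- Ring order: ring B is the carvone ring, and ring A is closed in step 4.

**Assumption.** Labdane numbering is used. α and β refer to the usual labdane drawing (ring A left, C10 top centre). In that drawing the target has 10α-CH3, 5β-H, 9β-H, 4α-CH3 (C19, axial), 4β-CH2OH (C18, equatorial), 6β-OAc, 8β-OH and 8α-CH3. This equals ent-6α-acetoxy-8α,18-dihydroxylabda-13(16),14-diene.

Step 1
Reactants: 1 (S)-(+)-carvone
Product: 2 trans-6-methylcarvone
Conditions: LiN(i-Pr)2 (1.05 equiv), THF, −78 °C; MeI, −78 → 0 °C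
Reagents that add atoms: iodomethane, CI
Why: Kinetic deprotonation gives the cross-conjugated α′-enolate, which is C-methylated (enolate alkylation); the new centre (future C10, methyl mainly trans to isopropenyl) is flattened again in step 2, so its ratio does not matter.

Step 2
Reactants: 2 trans-6-methylcarvone; 3 acrylonitrile
Product: 4 cyanoethyl methylcarvone
Conditions: BnMe3N+ OH− (40% in MeOH, 0.1 equiv), t-BuOH, 25 °C
Reagents that add atoms: none
Why: In this base-catalysed Michael addition (cyanoethylation) of the tetrasubstituted α′-enolate, acrylonitrile approaches anti to the neighbouring isopropenyl group and fixes quaternary C10 with the C1–C3 arm trans to C4, the 8-methyl disfavours attack through the extended dienolate, and the protic medium quenches the α-cyano carbanion before a second Michael addition.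

Step 3
Reactants: 4 cyanoethyl methylcarvone
Product: 5 epoxy nitrile
Conditions: mCPBA (1.05 equiv), CH2Cl2, 0 °C
Reagents that add atoms: 3-chloroperoxybenzoic acid, OOC(=O)c1cccc(Cl)c1
Why: Prilezhaev epoxidation takes only the electron-rich 1,1-disubstituted alkene and leaves the enone; the 1:1 mixture at the oxirane carbon (C4) is harmless because C4 becomes a planar radical in step 4.

Step 4
Reactants: 5 epoxy nitrile
Product: 7 hydroxy dione, via ketimine 6 (not isolated)
Conditions: Cp2TiCl2 (2.5 equiv), Mn dust (8 equiv), THF, 25 °C, slow addition of 5; then 1 M HCl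
Reagents that add atoms: water, O
Why: Trivalent titanium opens the 2,2-disubstituted epoxide by single-electron transfer (Nugent–RajanBabu reductive opening) to the tertiary β-titanoxy radical at C4, which adds 6-exo to the nitrile carbon C3 (titanocene epoxynitrile cyclisation), the iminyl radical is trapped by a second Cp2TiCl and hydrolysed; both epoxide epimers converge, and in the chair transition state the bulky CH2OTiCp2Cl sits equatorial with the methyl axial (syn to 10-CH3), which sets C4 on a trans ring fusion already fixed by C5 and C10.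

Step 5
Reactants: 7 hydroxy dione
Product: 9 hydroxy enone, via tosylhydrazone 8 (not isolated)
Conditions: TsNHNH2, EtOH, 50 °C; concentrate; catecholborane, CHCl3, −10 °C; NaOAc·3H2O, reflux
Reagents that add atoms: none
Why: Only the saturated C3 ketone condenses, because the C9 enone is flanked by quaternary C10 and the 8-methyl and s-trans enones resist catecholborane; hydride addition followed by loss of sulfinate and N2 gives CH2 (Kabalka form of the Caglioti tosylhydrazone reduction) without touching a stereocentre.

Step 6
Reactants: 9 hydroxy enone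
Product: 11 dihydrofuran dienone, via hydroxy enedione 10 (not isolated)
Conditions: Pd(OH)2/C (5 mol %), t-BuOOH (5 equiv), K2CO3 (0.25 equiv), CH2Cl2, 4 °C; filter; PPTS (10 mol %), benzene, reflux (Dean–Stark)
Reagents that add atoms: tert-butyl hydroperoxide, CC(C)(C)OO
Why: Peroxy-radical γ-oxidation of the enone to the 1,4-enedione places oxygen on C6, the only γ-CH2, and acid-catalysed cyclodehydration of the γ-hydroxy ketone (equatorial C18-OH lies next to C6=O) gives a flat 2,3-dihydrofuran that masks the more accessible C6 carbonyl and 18-OH together; C5 is sp2 for now and is reset in step 10.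

Step 7
Reactants: 11 dihydrofuran dienone
Product: 12 9-methylene triene ether
Conditions: Ph3PCH3Br (3 equiv), KOt-Bu (2.8 equiv), toluene, 80 °C
Reagents that add atoms: methyltriphenylphosphonium bromide, C[P+](c1ccccc1)(c1ccccc1)c1ccccc1.[Br-]
Why: Wittig methylenation of the only remaining carbonyl (C9) installs C11; the substrate has no OH and no enolisable α-H, so the hindered ketone can be forced with excess ylide.

Step 8
Reactants: 13 isoprene
Product: 14 (E)-1,4-dibromo-2-methylbut-2-ene
Conditions: Br2 (1 equiv), CH2Cl2, −20 °C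
Reagents that add atoms: bromine, BrBr
Why: Electrophilic 1,4-addition of bromine to the conjugated diene gives the thermodynamically preferred (E)-1,4-dibromide.

Step 9
Reactants: 14 (E)-1,4-dibromo-2-methylbut-2-ene
Product: 15 2-(bromomethyl)buta-1,3-diene
Conditions: DMPU, 120 °C, reduced pressure (product distils)
Reagents that add atoms: none
Why: Thermal 1,4-dehydrobromination (methyl H and C4-Br are lost) regenerates a diene, and distillation removes the volatile product before it polymerises.

Step 10
Reactants: 12 9-methylene triene ether; 15 2-(bromomethyl)buta-1,3-diene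
Product: 18 18-hydroxy enone, via B-alkyl-9-BBN borane 16 (not isolated), via labdane dienol ether 17 (not isolated)
Conditions: 9-BBN-H (1.3 equiv), THF, 0 → 40 °C; KOt-Bu (1.3 equiv), CuOAc (10 mol %), 15 (1.5 equiv), THF, 25 °C; then 1 M HCl, THF, 25 °C
Reagents that add atoms: water, O
Why: Hydroboration puts boron on the terminal C11 and delivers H to C9 from the β face opposite 10α-CH3 (sets 9β-H), copper-catalysed allyl–alkyl coupling of the alkylborate forms C11–C12 (direct and allylic displacement on 15 give the same product), and enol-ether hydrolysis frees the 6-ketone and 18-OH with C5 protonated opposite the axial methyls, giving the also thermodynamic trans decalin (5β-H).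

Step 11
Reactants: 18 18-hydroxy enone
Product: 19 epoxy ketone
Conditions: 30% H2O2, NaOH (0.5 equiv), MeOH, 0 °C
Reagents that add atoms: hydrogen peroxide, OO
Why: Weitz–Scheffer nucleophilic epoxidation touches only the enone and not the side-chain diene, and hydroperoxide attacks C8 from the β face, anti to the syn-axial 10α-CH3, which fixes the C8–O configuration.

Step 12
Reactants: 19 epoxy ketone
Product: 21 andalusol, via hydroxy ketone 20 (not isolated)
Conditions: SmI2 (6 equiv, 0.1 M in THF), H2O (50 equiv), −78 → 25 °C
Reagents that add atoms: none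
Why: SmI2 cleaves the Cα–O bond of the α,β-epoxy ketone (reductive opening at C7) and keeps the tertiary 8β-OH, and further ketyl reduction of the 6-ketone under thermodynamic control, as in dissolving-metal reductions, gives the equatorial 6β-alcohol; the unactivated diene is not reduced.

Step 13
Reactants: 21 andalusol
Product: 23 6-O-acetylandalusol (target), via cyclic orthoacetate 22 (not isolated)
Conditions: MeC(OMe)3 (3 equiv), PPTS (5 mol %), CH2Cl2, 25 °C; then AcOH–H2O 4:1, 0 °C
Reagents that add atoms: trimethyl orthoacetate, CC(OC)(OC)OC; water, O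
Why: Proposed new method: the parallel equatorial C6–O and C4–CH2O bonds (O···O about 2.5 Å) should allow a seven-membered cyclic orthoacetate, whose hemi-orthoester on mild hydrolysis expels the less hindered primary oxygen and leaves the acetate on the secondary O6; the closest known reaction is kinetic opening of 1,2- and 1,3-diol orthoesters to the ester of the more hindered hydroxyl, and the tertiary 8-OH cannot bridge.

**Compound list**
1 | (S)-(+)-carvone, (5S)-2-methyl-5-(prop-1-en-2-yl)cyclohex-2-en-1-one | O=C1C[C@@H](C(C)=C)CC=C1C | starting material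
2 | trans-6-methylcarvone, (5S,6R)-2,6-dimethyl-5-(prop-1-en-2-yl)cyclohex-2-en-1-one (major epimer; the 6-epimer reacts alike) | O=C1[C@H](C)[C@@H](C(C)=C)CC=C1C | intermediate
3 | acrylonitrile | C=CC#N | starting material
4 | cyanoethyl methylcarvone, 3-[(1R,6R)-1,3-dimethyl-2-oxo-6-(prop-1-en-2-yl)cyclohex-3-en-1-yl]propanenitrile (cyanoethyl trans to isopropenyl) | O=C1[C@](C)(CCC#N)[C@@H](C(C)=C)CC=C1C | intermediate
5 | epoxy nitrile, 3-[(1R,6S)-1,3-dimethyl-6-(2-methyloxiran-2-yl)-2-oxocyclohex-3-en-1-yl]propanenitrile (1:1 at the oxirane carbon) | O=C1[C@](C)(CCC#N)[C@@H](C2(C)CO2)CC=C1C | intermediate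
6 | ketimine: trans-decalin, 3-imino, 9-oxo, 7-ene, 8-CH3, 10α-CH3, 5β-H, 4α-CH3, 4β-CH2OH | O=C1[C@]2(C)CCC(=N)[C@](C)(CO)[C@H]2CC=C1C | intermediate
7 | hydroxy dione: as 6 but 3-oxo | O=C1[C@]2(C)CCC(=O)[C@](C)(CO)[C@H]2CC=C1C | intermediate
8 | tosylhydrazone of the 3-ketone of 7 | O=C1[C@]2(C)CCC(=NNS(=O)(=O)c3ccc(C)cc3)[C@](C)(CO)[C@H]2CC=C1C | intermediate
9 | hydroxy enone, (4aR,5S,8aR)-5-(hydroxymethyl)-2,5,8a-trimethyl-4a,5,6,7,8,8a-hexahydronaphthalen-1(4H)-one (9-oxo, 7-ene, 10α-CH3, 5β-H, 4α-CH3, 4β-CH2OH) | O=C1[C@]2(C)CCC[C@](C)(CO)[C@H]2CC=C1C | intermediate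
10 | hydroxy enedione: as 9 with an additional 6-oxo group | O=C1[C@]2(C)CCC[C@](C)(CO)[C@H]2C(=O)C=C1C | intermediate
11 | dihydrofuran dienone: C18–O–C6 ether, 5(6)- and 7-ene, 9-oxo, 10α-CH3, 4α-CH3 | O=C1[C@]2(C)CCC[C@]3(C)COC(C=C1C)=C23 | intermediate
12 | 9-methylene triene ether: as 11 with C9=C11H2 | C=C1[C@]2(C)CCC[C@]3(C)COC(C=C1C)=C23 | intermediate
13 | isoprene | C=CC(C)=C | starting material
14 | (E)-1,4-dibromo-2-methylbut-2-ene | BrC/C=C(\C)CBr | intermediate
15 | 2-(bromomethyl)buta-1,3-diene | C=CC(=C)CBr | intermediate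
16 | B-alkyl-9-BBN borane: C11–B(9-BBN), 9β-H, otherwise as 12 | C(B1C2CCCC1CCC2)[C@H]3[C@]4(C)CCC[C@]5(C)COC(C=C3C)=C45 | intermediate
17 | labdane dienol ether: 6,18-epoxy-ent-labda-5,7,13(16),14-tetraene, 9β-H | C=CC(=C)CC[C@H]1[C@]2(C)CCC[C@]3(C)COC(C=C1C)=C23 | intermediate
18 | 18-hydroxy enone: ent-18-hydroxylabda-7,13(16),14-trien-6-one, 5β-H, 9β-H | C=CC(=C)CC[C@H]1[C@]2(C)CCC[C@](C)(CO)[C@H]2C(=O)C=C1C | intermediate
19 | epoxy ketone: 7β,8β-epoxide of 18 | C=CC(=C)CC[C@H]1[C@]2(C)CCC[C@](C)(CO)[C@H]2C(=O)[C@@H]3O[C@]13C | intermediate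
20 | hydroxy ketone: 8β,18-dihydroxy-6-ketone, 8α-CH3 | C=CC(=C)CC[C@H]1[C@]2(C)CCC[C@](C)(CO)[C@H]2C(=O)C[C@]1(C)O | intermediate
21 | andalusol: ent-labda-13(16),14-diene-6α,8α,18-triol (6β-OH and 8β-OH in the drawing, both equatorial) | C=CC(=C)CC[C@H]1[C@]2(C)CCC[C@](C)(CO)[C@H]2[C@H](O)C[C@]1(C)O | intermediate
22 | cyclic orthoacetate: 6,18-O-(1-methoxyethylidene)andalusol (orthoester carbon undefined) | C=CC(=C)CC[C@H]1[C@]2(C)CCC[C@]3(C)COC(C)(OC)O[C@@H]([C@@H]23)C[C@]1(C)O | intermediate
23 | 6-O-acetylandalusol: ent-6α-acetoxy-8α,18-dihydroxylabda-13(16),14-diene | C=CC(=C)CC[C@H]1[C@]2(C)CCC[C@](C)(CO)[C@H]2[C@H](OC(C)=O)C[C@]1(C)O | target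

**Step count.** There are 13 steps in total. The longest linear sequence is 11 steps (steps 1–7 and 10–13).

**Steps most likely to fail**

Step 4 carries the most risk, because a hindered tertiary radical adds only slowly to a nitrile. The fallback sets out from 2 and comes back at 9. It keeps the titanium-generated C4 radical but gives it a much better acceptor and a different ring-closure mode.
- Compound 2 is alkylated (LiN(i-Pr)2, methyl 2-(bromomethyl)acrylate), anti to the isopropenyl group, to the acrylate ketone F1.
- mCPBA then gives the epoxy acrylate F2.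
- Cp2TiCl (from Cp2TiCl2 and Mn) closes ring A by 6-endo conjugate (Giese) addition of C4 to the acrylate CH2, giving the C2 hydroxy ester F3.
- LiOH gives the hydroxy acid F4.
- Photoredox hydrodecarboxylation (9-mesityl-10-methylacridinium perchlorate, PhSSPh, blue light) delivers 9, so step 5 is no longer needed.

Step 10 is the second risk, because transmetalation of the β-branched borane may be sluggish. The fallback sets out from 12 and comes back at 17, and it swaps the roles of the two coupling partners.
- Borane 16 is oxidised (NaOH, H2O2) to the C11 primary alcohol F5.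
- PPh3, I2 and imidazole convert F5 into the C11 iodide F6.
- Compound 15 and Mg give isoprenylmagnesium bromide F7.
- Li2CuCl4-catalysed coupling of F6 with F7 gives 17, which is hydrolysed to 18 as before.

Step 13 is the third risk, because the seven-membered orthoester may not form or may open the wrong way. The fallback sets out from 21 and comes back at 23.
- Ac2O, DMAP and pyridine give the 6,18-diacetate F8, and the tertiary 8-OH stays free.
- Candida antarctica lipase B in MeOH and t-BuOMe removes only the primary 18-acetate to give 23.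

**Further compounds**
F1 | step 4 | acrylate ketone, methyl 2-{[(1R,6R)-1,3-dimethyl-2-oxo-6-(prop-1-en-2-yl)cyclohex-3-en-1-yl]methyl}acrylate | O=C1[C@](C)(CC(=C)C(=O)OC)[C@@H](C(C)=C)CC=C1C
F2 | step 4 | epoxy acrylate (1:1 at the oxirane carbon) | O=C1[C@](C)(CC(=C)C(=O)OC)[C@@H](C2(C)CO2)CC=C1C
F3 | step 4 | C2 hydroxy ester (as 9 with 2-CO2CH3, C2 undefined) | O=C1[C@]2(C)CC(C(=O)OC)C[C@](C)(CO)[C@H]2CC=C1C
F4 | step 4 | hydroxy acid (as 9 with 2-CO2H, C2 undefined) | O=C1[C@]2(C)CC(C(=O)O)C[C@](C)(CO)[C@H]2CC=C1C
F5 | step 10 | C11 primary alcohol (9β-H, otherwise as 12) | OC[C@H]1[C@]2(C)CCC[C@]3(C)COC(C=C1C)=C23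
F6 | step 10 | C11 iodide | IC[C@H]1[C@]2(C)CCC[C@]3(C)COC(C=C1C)=C23
F7 | step 10 | isoprenylmagnesium bromide | C=CC(=C)C[Mg]Br
F8 | step 13 | andalusol 6,18-diacetate | C=CC(=C)CC[C@H]1[C@]2(C)CCC[C@](C)(COC(C)=O)[C@H]2[C@H](OC(C)=O)C[C@]1(C)O
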